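**Plan**

- Locants (azulene numbering): C-1/C-2 epoxide carbons (C-2 bears CH3), C-3 CH2, C-3a/C-8a ring fusion, C-4 CH(iPr), C-5 CH–O–aroyl, C-6 CH2, C-7 C(CH3)OH, C-8 CH2; β is the face of H-3a.
- Retrosynthesis: aryl ester and epoxide off; C-5 carbinol from the C-5 ketone; C-7 carbinol from a C6=C7 enone; C6–C7 cut (aldol condensation) to a cyclopentene carrying two methyl-ketone chains; then C8–C8a and C3a–C4 cut together.
- Enabling feature: the C1=C2 double bond (epoxide precursor) lies allylic to C-8a, and C-4 and C-8 are each α to an oxygenated carbon (C-5, C-7). Both bonds are therefore ester-enolate [3,3] bonds, relayed through a trans-1-methylcyclopent-3-ene-1,2-diol with oxygens on the future C-1 and C-2.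
- Forward: (R)-linalool → cyclopentene trans-diol (metathesis, ene oxidation, directed reduction) → isovalerate/acetate → one-pot double Ireland–Claisen (both chains, alkene ends at C1=C2) → diketone → seven-membered ring by aldol condensation → C-7 and C-5 carbinols, ester, epoxide.
- Stereochemistry: C-3a/C-8a by suprafacial transfer from the two C–O bonds of the trans-diol (which derives from the linalool carbinol centre); C-4 by equilibration next to the C-5 ketone; C-7 by catalyst-controlled conjugate borylation; C-5 and the epoxide by delivery from the C-7 hydroxyl.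

Key step: step 6

Remark: the side-chain centre that becomes C-4 is carried as an epimer mixture from step 6 and is equilibrated in step 8; (R)-(−)-linalool of high enantiomeric purity is assumed.

Step 1
Reactants: 1 (R)-(−)-linalool
Product: 2 (1R)-1-methylcyclopent-2-en-1-ol
Conditions: second-generation Grubbs catalyst RuCl2(=CHPh)(PCy3)(H2IMes) (1 mol%), CH2Cl2, 40 °C
Reagents that add atoms: none
Why: Ring-closing metathesis of the 1,6-diene, accelerated by the tertiary allylic hydroxyl; no bond to the carbinol stereocentre is touched, so 2 keeps the R configuration.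

Step 2
Reactants: 2 (1R)-1-methylcyclopent-2-en-1-ol
Product: 5 (5R)-5-hydroxy-5-methylcyclopent-2-en-1-one, via allylic hydroperoxide 3 (not isolated), via peroxy acetate 4 (not isolated)
Conditions: O2, hν (visible), tetraphenylporphyrin (cat.), CH2Cl2, 0 °C; then Ac2O, pyridine, 0 °C to rt
Reagents that add atoms: dioxygen, O=O (one oxygen stays); acetic anhydride, CC(=O)OC(C)=O (acetyl in 4 only)
Why: Schenck ene reaction of singlet oxygen, which can place oxygen only on the alkene carbon next to the quaternary carbinol carbon (the sole allylic hydrogens are on the far side) and so shifts the double bond, followed by Kornblum–DeLaMare-type loss of acetic acid to the enone; the transient hydroperoxide centre is erased and the tertiary centre is kept.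

Step 3
Reactants: 5 (5R)-5-hydroxy-5-methylcyclopent-2-en-1-one
Product: 6 (1R,2R)-1-methylcyclopent-3-ene-1,2-diol
Conditions: Me4N[BH(OAc)3], MeCN/AcOH (1:1), −20 °C
Reagents that add atoms: none
Why: Hydroxyl-directed 1,2-reduction with triacetoxyborohydride (Saksena–Evans type): the tertiary hydroxyl binds boron and hands hydride to the carbonyl on its own face, so the new secondary hydroxyl is trans to it.

Step 4
Reactants: 6 (1R,2R)-1-methylcyclopent-3-ene-1,2-diol; 7 3-methylbutanoyl chloride
Product: 8 (1R,5R)-5-hydroxy-5-methylcyclopent-2-en-1-yl 3-methylbutanoate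
Conditions: pyridine, CH2Cl2, −20 to 0 °C
Reagents that add atoms: none
Why: Acylation of the secondary allylic alcohol by an acid chloride; the tertiary alcohol does not react with pyridine alone at low temperature and no stereocentre is touched.

Step 5
Reactants: 8 (1R,5R)-5-hydroxy-5-methylcyclopent-2-en-1-yl 3-methylbutanoate
Product: 9 (1R,5R)-5-acetoxy-5-methylcyclopent-2-en-1-yl 3-methylbutanoate
Conditions: Ac2O, Et3N, DMAP (cat.), CH2Cl2, rt
Reagents that add atoms: acetic anhydride, CC(=O)OC(C)=O
Why: DMAP-catalysed (Steglich-type) acetylation of the tertiary alcohol, without change at either stereocentre.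

Step 6
Reactants: 9 (1R,5R)-5-acetoxy-5-methylcyclopent-2-en-1-yl 3-methylbutanoate
Product: 13 2-[(1R,2S)-2-(carboxymethyl)-4-methylcyclopent-3-en-1-yl]-3-methylbutanoic acid, via bis(silyl ketene acetal) 10 (not isolated), via mono-rearranged silyl ester 11 (not isolated), via bis(trimethylsilyl) ester 12 (not isolated)
Conditions: LiN(iPr)2 (2.4 equiv), Me3SiCl/Et3N (in situ), THF, −78 °C; then rt to 60 °C; aq. HCl
Reagents that add atoms: chlorotrimethylsilane, C[Si](C)(C)Cl (silicon in 10 to 12 only, none in 13)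
Why: Both esters are converted into silyl ketene acetals; only the isovalerate on the future C-1 is allylic, so its [3,3] shift comes first, forms C3a–C4 and moves the double bond to C1=C8a, which makes the acetate-derived ketene acetal on C-2 allylic, and the second [3,3] shift then forms C8a–C8 and leaves the C1=C2 alkene. The closest known reaction type is the Ireland–Claisen rearrangement of cyclic secondary and tertiary allylic esters, here run twice in relay. No ring is closed; each bond forms through a six-membered pericyclic transition state held on the cyclopentene. C-3a is set by the C1–O bond and C-8a by the C2–O bond, each new C–C bond arising on the face from which its oxygen departs, so the trans-diol gives trans side chains; the centre α to the new carboxyl (future C-4) is not controlled here. The step needs order and regiochemistry, and the substrate secures both: the acetate becomes allylic only after the first shift, and each shift can end only at the γ-carbon of its allyl unit; the internal Me3SiCl quench at −78 °C suppresses ester condensation.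

Step 7
Reactants: 13 2-[(1R,2S)-2-(carboxymethyl)-4-methylcyclopent-3-en-1-yl]-3-methylbutanoic acid
Product: 14 4-methyl-3-[(1R,2S)-4-methyl-2-(2-oxopropyl)cyclopent-3-en-1-yl]pentan-2-one
Conditions: MeLi (6 equiv), Et2O, 0 °C to rt; reverse quench into cold aq. HCl
Reagents that add atoms: methyllithium, [Li]C
Why: Addition of methyllithium to the lithium carboxylates gives gem-diolates that collapse to the two methyl ketones only on acidic work-up (classical acid-to-methyl-ketone conversion); the ring stereocentres are not touched.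

Step 8
Reactants: 14 4-methyl-3-[(1R,2S)-4-methyl-2-(2-oxopropyl)cyclopent-3-en-1-yl]pentan-2-one
Product: 16 2,7-dimethyl-4β-(propan-2-yl)-3a,4,8,8a-tetrahydroazulen-5(3H)-one (3aβH,8aαH), via aldol adduct 15 (not isolated)
Conditions: KOH, MeOH, 60 °C
Reagents that add atoms: none
Why: Intramolecular aldol condensation in which the methyl of the hindered ketone adds to the unhindered 2-oxopropyl carbonyl (the two five-membered closures would give a trans-bicyclo[3.3.0]octane and attack on the hindered carbonyl is slow), dehydration to the conjugated enone drives the seven-membered closure, and C-4 equilibrates under the same conditions to the isomer with isopropyl trans to C-3 (β); C-3a and C-8a are not acidic.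

Step 9
Reactants: 16 2,7-dimethyl-4β-(propan-2-yl)-3a,4,8,8a-tetrahydroazulen-5(3H)-one (3aβH,8aαH)
Product: 18 7β-hydroxy-2,7-dimethyl-4β-(propan-2-yl)-3a,4,6,7,8,8a-hexahydroazulen-5(3H)-one (3aβH,8aαH), via tertiary boronate 17 (not isolated)
Conditions: B2pin2, CuCl (5 mol%), NaOtBu (10 mol%), QuinoxP* (6 mol%, the antipode that directs boron to the β face), MeOH (2 equiv), THF, rt; then NaBO3·4H2O, THF/H2O
Reagents that add atoms: bis(pinacolato)diboron, CC1(C)OB(OC1(C)C)B1OC(C)(C)C(C)(C)O1 (boron in 17 only); sodium perborate NaBO3, [Na+].[O-]OB=O (the C-7 oxygen)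
Why: Copper-catalysed conjugate borylation of the β,β-disubstituted cycloheptenone followed by perborate oxidation with retention should give the tertiary aldol; the chiral Cu–bisphosphine complex sets C-7 with boron, and hence OH, on the β face.

Step 10
Reactants: 18 7β-hydroxy-2,7-dimethyl-4β-(propan-2-yl)-3a,4,6,7,8,8a-hexahydroazulen-5(3H)-one (3aβH,8aαH)
Product: 19 2,7-dimethyl-4β-(propan-2-yl)-3,3a,4,5,6,7,8,8a-octahydroazulene-5α,7β-diol (3aβH,8aαH)
Conditions: Me4N[BH(OAc)3], MeCN/AcOH (1:1), −20 °C
Reagents that add atoms: none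
Why: Saksena–Evans reduction: hydride is delivered intramolecularly from the C7–O–B species to the β face of the C-5 carbonyl, giving the anti (5α,7β) 1,3-diol with the new hydroxyl trans to the 4β-isopropyl group.

Step 11
Reactants: 19 2,7-dimethyl-4β-(propan-2-yl)-3,3a,4,5,6,7,8,8a-octahydroazulene-5α,7β-diol (3aβH,8aαH); 20 4-acetoxybenzoyl chloride
Product: 21 7β-hydroxy-2,7-dimethyl-4β-(propan-2-yl)-3,3a,4,5,6,7,8,8a-octahydroazulen-5α-yl 4-acetoxybenzoate (3aβH,8aαH)
Conditions: pyridine, DMAP (cat.), CH2Cl2, 0 °C to rt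
Reagents that add atoms: none
Why: Acylation of the secondary C-5 alcohol by the aroyl chloride; the tertiary C-7 alcohol is too hindered to react and no stereocentre changes.

Step 12
Reactants: 21 7β-hydroxy-2,7-dimethyl-4β-(propan-2-yl)-3,3a,4,5,6,7,8,8a-octahydroazulen-5α-yl 4-acetoxybenzoate (3aβH,8aαH)
Product: 22 1β,2β-epoxy-7β-hydroxy-2,7-dimethyl-4β-(propan-2-yl)decahydroazulen-5α-yl 4-acetoxybenzoate (3aβH,8aαH)
Conditions: VO(acac)2 (5 mol%), t-BuOOH, toluene, rt
Reagents that add atoms: tert-butyl hydroperoxide, CC(C)(C)OO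
Why: Vanadium-catalysed hydroxyl-directed epoxidation (Sharpless–Michaelson type) of the bishomoallylic tertiary alcohol: the C7–O–V peroxide sits on the β face, the face of the C8a–C8 bond, and should deliver oxygen to the β face of C1=C2; ester and aryl acetate are inert.

Step 13
Reactants: 22 1β,2β-epoxy-7β-hydroxy-2,7-dimethyl-4β-(propan-2-yl)decahydroazulen-5α-yl 4-acetoxybenzoate (3aβH,8aαH)
Product: 23 1β,2β-epoxy-7β-hydroxy-2,7-dimethyl-4β-(propan-2-yl)decahydroazulen-5α-yl 4-hydroxybenzoate (3aβH,8aαH), the target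
Conditions: K2CO3 (0.2 equiv), MeOH, 0 °C
Reagents that add atoms: none
Why: Base-catalysed methanolysis (transesterification) of the aryl acetate, much faster than attack on the hindered secondary benzoate, which is further deactivated once the phenoxide forms; epoxide and stereocentres are unaffected.

**Compound list**

1 | (R)-(−)-linalool, (3R)-3,7-dimethylocta-1,6-dien-3-ol | C[C@@](C=C)(O)CCC=C(C)C | starting material
2 | (1R)-1-methylcyclopent-2-en-1-ol | C[C@@]1(O)CCC=C1 | intermediate
3 | (1R)-2-hydroperoxy-1-methylcyclopent-3-en-1-ol (C-2 epimers) | C[C@@]1(O)CC=CC1OO | intermediate (not isolated)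
4 | (5R)-5-hydroxy-5-methylcyclopent-2-en-1-yl ethaneperoxoate (C-1 epimers) | C[C@@]1(O)CC=CC1OOC(C)=O | intermediate (not isolated)
5 | (5R)-5-hydroxy-5-methylcyclopent-2-en-1-one | C[C@@]1(O)CC=CC1=O | intermediate
6 | (1R,2R)-1-methylcyclopent-3-ene-1,2-diol (trans) | C[C@@]1(O)CC=C[C@H]1O | intermediate
7 | 3-methylbutanoyl chloride | CC(C)CC(Cl)=O | starting material
8 | (1R,5R)-5-hydroxy-5-methylcyclopent-2-en-1-yl 3-methylbutanoate | C[C@@]1(O)CC=C[C@H]1OC(=O)CC(C)C | intermediate
9 | (1R,5R)-5-acetoxy-5-methylcyclopent-2-en-1-yl 3-methylbutanoate | C[C@@]1(OC(C)=O)CC=C[C@H]1OC(=O)CC(C)C | intermediate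
10 | bis(trimethylsilyl ketene acetal) of 9 (ketene acetal geometry not specified) | C[C@@]1(OC(=C)O[Si](C)(C)C)CC=C[C@H]1OC(O[Si](C)(C)C)=CC(C)C | intermediate (not isolated)
11 | trimethylsilyl 3-methyl-2-[(1R,4R)-4-methyl-4-{[1-(trimethylsilyloxy)ethenyl]oxy}cyclopent-2-en-1-yl]butanoate (C-2 epimers) | C[C@@]1(OC(=C)O[Si](C)(C)C)C[C@@H](C(C(C)C)C(=O)O[Si](C)(C)C)C=C1 | intermediate (not isolated)
12 | bis(trimethylsilyl) ester of 13 | CC(C)C(C(=O)O[Si](C)(C)C)[C@@H]1CC(C)=C[C@H]1CC(=O)O[Si](C)(C)C | intermediate (not isolated)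
13 | 2-[(1R,2S)-2-(carboxymethyl)-4-methylcyclopent-3-en-1-yl]-3-methylbutanoic acid (side chains trans; butanoic C-2 epimers) | CC(C)C(C(=O)O)[C@@H]1CC(C)=C[C@H]1CC(=O)O | intermediate
14 | 4-methyl-3-[(1R,2S)-4-methyl-2-(2-oxopropyl)cyclopent-3-en-1-yl]pentan-2-one (C-3 epimers) | CC(C)C(C(C)=O)[C@@H]1CC(C)=C[C@H]1CC(C)=O | intermediate
15 | 7-hydroxy-2,7-dimethyl-4-(propan-2-yl)-3a,4,6,7,8,8a-hexahydroazulen-5(3H)-one (3aβH,8aαH; C-4 and C-7 epimers) | CC(C)C1[C@@H]2CC(C)=C[C@H]2CC(C)(O)CC1=O | intermediate (not isolated)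
16 | 2,7-dimethyl-4β-(propan-2-yl)-3a,4,8,8a-tetrahydroazulen-5(3H)-one (3aβH,8aαH; trans-fused; C1=C2 and C6=C7) | CC(C)[C@H]1[C@@H]2CC(C)=C[C@H]2CC(C)=CC1=O | intermediate
17 | 2,7-dimethyl-4β-(propan-2-yl)-7β-(4,4,5,5-tetramethyl-1,3,2-dioxaborolan-2-yl)-3a,4,6,7,8,8a-hexahydroazulen-5(3H)-one (3aβH,8aαH) | CC(C)[C@H]1[C@@H]2CC(C)=C[C@H]2C[C@@](C)(B3OC(C)(C)C(C)(C)O3)CC1=O | intermediate (not isolated)
18 | 7β-hydroxy-2,7-dimethyl-4β-(propan-2-yl)-3a,4,6,7,8,8a-hexahydroazulen-5(3H)-one (3aβH,8aαH) | CC(C)[C@H]1[C@@H]2CC(C)=C[C@H]2C[C@@](C)(O)CC1=O | intermediate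
19 | 2,7-dimethyl-4β-(propan-2-yl)-3,3a,4,5,6,7,8,8a-octahydroazulene-5α,7β-diol (3aβH,8aαH) | CC(C)[C@H]1[C@@H]2CC(C)=C[C@H]2C[C@@](C)(O)C[C@@H]1O | intermediate
20 | 4-acetoxybenzoyl chloride | CC(=O)Oc1ccc(cc1)C(Cl)=O | starting material
21 | 7β-hydroxy-2,7-dimethyl-4β-(propan-2-yl)-3,3a,4,5,6,7,8,8a-octahydroazulen-5α-yl 4-acetoxybenzoate (3aβH,8aαH) | CC(C)[C@H]1[C@@H]2CC(C)=C[C@H]2C[C@@](C)(O)C[C@@H]1OC(=O)c1ccc(OC(C)=O)cc1 | intermediate
22 | 1β,2β-epoxy-7β-hydroxy-2,7-dimethyl-4β-(propan-2-yl)decahydroazulen-5α-yl 4-acetoxybenzoate (3aβH,8aαH) | CC(C)[C@H]1[C@@H]2C[C@@]3(C)O[C@H]3[C@H]2C[C@@](C)(O)C[C@@H]1OC(=O)c1ccc(OC(C)=O)cc1 | intermediate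
23 | 1β,2β-epoxy-7β-hydroxy-2,7-dimethyl-4β-(propan-2-yl)decahydroazulen-5α-yl 4-hydroxybenzoate (3aβH,8aαH) | CC(C)[C@H]1[C@@H]2C[C@@]3(C)O[C@H]3[C@H]2C[C@@](C)(O)C[C@@H]1OC(=O)c1ccc(O)cc1 | target

**Step count and risks**

Total step count: 13. Longest linear sequence: 13 steps (1 to 23); 7 and 20 are used as purchased.

Steps most likely to fail:

Step 8. The seven-membered aldol closure may be slow or close in the other direction, with intermolecular aldol reactions taking over. Fallback (ring closure by olefin metathesis instead of aldol chemistry), setting out from 14: Wittig methylenation (Ph3P=CH2, 1 equiv, THF, 0 °C) of the less hindered 2-oxopropyl ketone gives the isopropenyl ketone 4-methyl-3-[(1R,2S)-4-methyl-2-(2-methylprop-2-en-1-yl)cyclopent-3-en-1-yl]pentan-2-one F1. Kinetic enolisation of the remaining methyl ketone (LiN(iPr)2, −78 °C) and reaction with CH2=NMe2+ I− gives the Mannich base F2, which is quaternised with MeI to the trimethylammonium iodide F3 and eliminated with NaHCO3 to the vinyl ketone F4. Ring-closing metathesis of F4 (second-generation Hoveyda–Grubbs catalyst RuCl2(=CH-C6H4-2-OiPr)(H2IMes), toluene, 80 °C) and equilibration of C-4 with DBU bring the route back to 16.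

Step 9. Boron delivery to C-7 may show poor facial selectivity (catalyst and substrate bias mismatched), or retro-aldol cleavage may occur during the oxidation. Fallback (relay of stereochemistry from C-5 instead of catalyst control), setting out from 16: LiBH(s-Bu)3 reduces the C-5 carbonyl from the α face, anti to the 4β-isopropyl group, to the 5β allylic alcohol F5. VO(acac)2/t-BuOOH epoxidises C6=C7 syn to that hydroxyl to give the 6β,7β-epoxy-5β-alcohol F6. NaAlH2(OCH2CH2OMe)2 opens the epoxide at C-6 to the 5β,7β-diol F7, and Dess–Martin oxidation of the secondary alcohol returns the route to 18.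

Step 12. Hydroxyl direction across the bishomoallylic distance may be too weak, so that oxygen is delivered to the α face. Fallback (reagent control instead of substrate direction), setting out from 21: epoxidation with the dioxirane formed from the fructose-derived Shi ketone, or its enantiomer, and KHSO5 (buffered MeCN/water, 0 °C), the ketone antipode being chosen for β-face attack on the trisubstituted alkene. This makes no new compound (F0) and comes back to the route at 22.

**Further compounds**

F1 | step 8 | 4-methyl-3-[(1R,2S)-4-methyl-2-(2-methylprop-2-en-1-yl)cyclopent-3-en-1-yl]pentan-2-one (C-3 epimers) | CC(C)C(C(C)=O)[C@@H]1CC(C)=C[C@H]1CC(C)=C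
F2 | step 8 | 1-(dimethylamino)-5-methyl-4-[(1R,2S)-4-methyl-2-(2-methylprop-2-en-1-yl)cyclopent-3-en-1-yl]hexan-3-one (Mannich base) | CN(C)CCC(=O)C(C(C)C)[C@@H]1CC(C)=C[C@H]1CC(C)=C
F3 | step 8 | trimethylammonium iodide of F2 | C[N+](C)(C)CCC(=O)C(C(C)C)[C@@H]1CC(C)=C[C@H]1CC(C)=C.[I-]
F4 | step 8 | 5-methyl-4-[(1R,2S)-4-methyl-2-(2-methylprop-2-en-1-yl)cyclopent-3-en-1-yl]hex-1-en-3-one (vinyl ketone) | C=CC(=O)C(C(C)C)[C@@H]1CC(C)=C[C@H]1CC(C)=C
F5 | step 9 | 2,7-dimethyl-4β-(propan-2-yl)-3,3a,4,5,8,8a-hexahydroazulen-5β-ol (3aβH,8aαH) | CC(C)[C@H]1[C@@H]2CC(C)=C[C@H]2CC(C)=C[C@H]1O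
F6 | step 9 | 6β,7β-epoxy-2,7-dimethyl-4β-(propan-2-yl)-3,3a,4,5,6,7,8,8a-octahydroazulen-5β-ol (3aβH,8aαH) | CC(C)[C@H]1[C@@H]2CC(C)=C[C@H]2C[C@@]3(C)O[C@H]3[C@H]1O
F7 | step 9 | 2,7-dimethyl-4β-(propan-2-yl)-3,3a,4,5,6,7,8,8a-octahydroazulene-5β,7β-diol (3aβH,8aαH) | CC(C)[C@H]1[C@@H]2CC(C)=C[C@H]2C[C@@](C)(O)C[C@H]1O
F0 | step 12 | none | none
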